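**Retrosynthetic overview**
- The C40 chain is cut at C11'=C12' and C11=C12 (two Wittig reactions) into a furanoid C15 phosphonium salt, commercial C10 trienedial and a cis-diol C15 phosphonium salt.
- Furanoid C15: the dihydrofuran ring is closed last through the O–C8' bond by cycloisomerization of an α-hydroxyallene; the allene (C8'–C9' bond) comes from an anti-SN2' coupling of an ethynyl carbinol carbonate with a C4 alkenylboronate.
- Diol C15: C6–C7 bond by acetylide addition of a commercial C6 enynol to the same ketone, then trans-reduction of the alkyne.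
- Both halves come from one ketone, silyl-protected (R)-2-hydroxy-2,6,6-trimethylcyclohexanone, made from (R)-linalool by an electro-initiated cobalt-hydride cycloisomerization (C1–C6 ring bond) and ozonolysis.
- Ring order: cyclohexane first (step 1), dihydrofuran second (step 7). C5/C5' are bought with linalool, C6/C6' are set by substrate-controlled addition, and C8' by relay from C6' through the allene axis.

Assumption: carotenoid numbering is used in the text (primed locants for the furanoid half), and natural (R)-(−)-linalool is taken at the enantiomeric purity of the commercial oil, minor stereoisomers being removed at the crystalline C40 stage.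

**Step 1**
Reactants: 1 (R)-(−)-linalool
Product: 2 (1R)-1,3,3-trimethyl-2-methylidenecyclohexan-1-ol
Conditions: Co(salen), Co(C16H14N2O2) (5 mol%), HFIP, n-Bu4NPF6, MeCN, undivided cell, graphite cathode, Zn anode, constant current, 0.3 F/mol, rt
Reagents that add atoms: none
Why: Proposed new method: a cathodically generated cobalt hydride (trivalent cobalt) transfers H• to the electron-rich trisubstituted alkene, the tertiary radical closes 6-exo-trig onto the carbinol-deactivated vinyl group to form the C1–C6 ring bond, and capture of the primary radical by divalent cobalt followed by β-hydride loss (only the ring C–H is available) releases the exocyclic alkene and regenerates the hydride, the closest known reaction types being cobalt–salen/silane MHAT cycloisomerization of dienes and cobalt-electrocatalytic HAT alkene isomerization; the linalool stereocentre (future C5 and C5') is not touched.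

**Step 2**
Reactants: 2 (1R)-1,3,3-trimethyl-2-methylidenecyclohexan-1-ol
Product: 4 (2R)-2-hydroxy-2,6,6-trimethylcyclohexan-1-one, via spiro ozonide 3 (not isolated)
Conditions: O3, CH2Cl2, −78 °C; then Me2S, −78 °C to rt
Reagents that add atoms: ozone, [O-][O+]=O
Why: Ozonolysis of the exocyclic 1,1-disubstituted alkene with reductive work-up gives the α-hydroxy ketone, which cannot enolize because both α-carbons are quaternary, so C5 is safe.

**Step 3**
Reactants: 4 (2R)-2-hydroxy-2,6,6-trimethylcyclohexan-1-one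
Product: 5 (2R)-2,6,6-trimethyl-2-[(triethylsilyl)oxy]cyclohexan-1-one
Conditions: TESOTf, 2,6-lutidine, CH2Cl2, −78 to 0 °C
Reagents that add atoms: triethylsilyl trifluoromethanesulfonate, CC[Si](CC)(CC)OS(=O)(=O)C(F)(F)F
Why: Silyl triflate silylation of the hindered tertiary alcohol installs a bulky, non-chelating group that sits axial and later shields one face of the carbonyl.

**Step 4**
Reactants: 6 ethyl but-2-ynoate
Product: 7 ethyl (2Z)-3-(4,4,5,5-tetramethyl-1,3,2-dioxaborolan-2-yl)but-2-enoate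
Conditions: B2pin2, CuCl (3 mol%), NaOt-Bu (6 mol%), Xantphos (3 mol%), MeOH (2 equiv), THF, rt
Reagents that add atoms: bis(pinacolato)diboron, CC1(C)OB(OC1(C)C)B1OC(C)(C)C(C)(C)O1
Why: Copper-boryl syn-addition to the ynoate (β-borylation, monovalent copper) followed by protonation puts boron β and trans to the ester, which fixes the later 9'E geometry.

**Step 5**
Reactants: 5 (2R)-2,6,6-trimethyl-2-[(triethylsilyl)oxy]cyclohexan-1-one; 8 ethynylmagnesium bromide
Product: 10 (1R,2R)-1-ethynyl-2,6,6-trimethyl-2-[(triethylsilyl)oxy]cyclohexyl methyl carbonate, via bromomagnesium alkoxide 9 (not isolated)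
Conditions: THF, 0 °C to rt; then ClCO2Me, 0 to 40 °C
Reagents that add atoms: methyl chloroformate, COC(=O)Cl
Why: Acetylide 1,2-addition to the non-enolizable ketone occurs axially and anti to the axial OSiEt3 group (Felkin–Anh, the other face is blocked by two axial α-substituents), which sets C6' with its oxygen cis to the C5' oxygen, and the alkoxide is trapped in situ as the carbonate.

**Step 6**
Reactants: 10 (1R,2R)-1-ethynyl-2,6,6-trimethyl-2-[(triethylsilyl)oxy]cyclohexyl methyl carbonate; 7 ethyl (2Z)-3-(4,4,5,5-tetramethyl-1,3,2-dioxaborolan-2-yl)but-2-enoate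
Product: 11 ethyl (2E,4Ra)-3-methyl-5-{(2R)-2,6,6-trimethyl-2-[(triethylsilyl)oxy]cyclohexylidene}penta-2,4-dienoate
Conditions: Pd(PPh3)4 (5 mol%), THF, 60 °C
Reagents that add atoms: none
Why: Palladium-catalysed coupling of a propargylic carbonate with an alkenylboronate (allene-forming cross-coupling) proceeds by anti-SN2' oxidative addition of zerovalent palladium, decarboxylation to the allenylpalladium methoxide, transmetalation and retentive reductive elimination, so the C6' configuration is transferred to the (Ra) allene axis while the C8'–C9' bond forms.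

**Step 7**
Reactants: 11 ethyl (2E,4Ra)-3-methyl-5-{(2R)-2,6,6-trimethyl-2-[(triethylsilyl)oxy]cyclohexylidene}penta-2,4-dienoate
Product: 13 ethyl (2E)-3-[(2S,7aR)-4,4,7a-trimethyl-2,4,5,6,7,7a-hexahydro-1-benzofuran-2-yl]but-2-enoate, via allenol 12 (not isolated)
Conditions: n-Bu4NF, AcOH, THF, 0 °C; then AgNO3 (20 mol%), acetone, rt, dark
Reagents that add atoms: none
Why: Fluoride desilylation is followed by silver-catalysed (monovalent silver) 5-endo cycloisomerization of the α-hydroxyallene to the 2,5-dihydrofuran, in which the in-plane hydroxyl attacks C8' and the allene axis is converted into the C8' centre (S, side chain cis to the C5' methyl).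

**Step 8**
Reactants: 13 ethyl (2E)-3-[(2S,7aR)-4,4,7a-trimethyl-2,4,5,6,7,7a-hexahydro-1-benzofuran-2-yl]but-2-enoate
Product: 14 (2E)-3-[(2S,7aR)-4,4,7a-trimethyl-2,4,5,6,7,7a-hexahydro-1-benzofuran-2-yl]but-2-en-1-ol
Conditions: i-Bu2AlH (2.5 equiv), CH2Cl2, −78 °C; aq. potassium sodium tartrate
Reagents that add atoms: none
Why: Aluminium hydride 1,2-reduction of the conjugated ester gives the allylic alcohol and removes the vinylogous acidity of the C8' hydrogen.

**Step 9**
Reactants: 14 (2E)-3-[(2S,7aR)-4,4,7a-trimethyl-2,4,5,6,7,7a-hexahydro-1-benzofuran-2-yl]but-2-en-1-ol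
Product: 16 {(2E)-3-[(2S,7aR)-4,4,7a-trimethyl-2,4,5,6,7,7a-hexahydro-1-benzofuran-2-yl]but-2-en-1-yl}triphenylphosphonium bromide, via allylic bromide 15 (not isolated)
Conditions: CBr4, PPh3, CH2Cl2, 0 °C; then PPh3, toluene, rt
Reagents that add atoms: carbon tetrabromide, BrC(Br)(Br)Br; triphenylphosphine, c1ccc(cc1)P(c1ccccc1)c1ccccc1
Why: Appel bromination of the primary allylic alcohol under neutral conditions and SN2 quaternization avoid the acid that would ionize the allylic C8'–O bond.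

**Step 10**
Reactants: 16 {(2E)-3-[(2S,7aR)-4,4,7a-trimethyl-2,4,5,6,7,7a-hexahydro-1-benzofuran-2-yl]but-2-en-1-yl}triphenylphosphonium bromide; 17 (2E,4E,6E)-2,7-dimethylocta-2,4,6-trienedial (3 equiv)
Product: 18 (2E,4E,6E,8E,10E)-2,7-dimethyl-11-[(2S,7aR)-4,4,7a-trimethyl-2,4,5,6,7,7a-hexahydro-1-benzofuran-2-yl]dodeca-2,4,6,8,10-pentaenal
Conditions: 1,2-epoxybutane, EtOH, 70 °C, Ar, dark
Reagents that add atoms: none
Why: Wittig olefination in which the epoxide scavenges HBr generates the semi-stabilized ylide only in the presence of excess dialdehyde, giving the mono-adduct with thermal equilibration of the new C11'=C12' bond to E and little lifetime for the ylide to disturb C8'.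

**Step 11**
Reactants: 5 (2R)-2,6,6-trimethyl-2-[(triethylsilyl)oxy]cyclohexan-1-one; 19 (2E)-3-methylpent-2-en-4-yn-1-ol
Product: 21 (2E)-5-{(1R,2R)-1-hydroxy-2,6,6-trimethyl-2-[(triethylsilyl)oxy]cyclohexyl}-3-methylpent-2-en-4-yn-1-ol, via dilithio dianion 20 (not isolated)
Conditions: n-BuLi (2 equiv per 19), THF, −78 to 0 °C; then 5, −78 °C to rt; H2O
Reagents that add atoms: none
Why: Acetylide 1,2-addition with the same axial, anti-to-OSiEt3 facial control as in step 5 forms the C6–C7 bond and sets C6 with its hydroxyl cis to the C5 oxygen.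

**Step 12**
Reactants: 21 (2E)-5-{(1R,2R)-1-hydroxy-2,6,6-trimethyl-2-[(triethylsilyl)oxy]cyclohexyl}-3-methylpent-2-en-4-yn-1-ol
Product: 23 (2E,4E)-5-[(1S,2R)-1,2-dihydroxy-2,6,6-trimethylcyclohexyl]-3-methylpenta-2,4-dien-1-ol, via silyl dienediol 22 (not isolated)
Conditions: NaAlH2(OCH2CH2OMe)2 (Red-Al), THF, 0 °C to rt; aq. potassium sodium tartrate; then n-Bu4NF, THF, rt
Reagents that add atoms: none
Why: Alkoxide-directed trans-hydroalumination of the propargylic alcohol gives the 7E alkene and fluoride then removes the silyl group, the C6 descriptor changing from R to S only because the alkenyl group ranks below the ring carbon.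

**Step 13**
Reactants: 23 (2E,4E)-5-[(1S,2R)-1,2-dihydroxy-2,6,6-trimethylcyclohexyl]-3-methylpenta-2,4-dien-1-ol
Product: 25 {(2E,4E)-5-[(1S,2R)-1,2-dihydroxy-2,6,6-trimethylcyclohexyl]-3-methylpenta-2,4-dien-1-yl}triphenylphosphonium bromide, via allylic bromide 24 (not isolated)
Conditions: CBr4 (1.05 equiv), PPh3, CH2Cl2, −20 °C; then PPh3, rt
Reagents that add atoms: carbon tetrabromide, BrC(Br)(Br)Br; triphenylphosphine, c1ccc(cc1)P(c1ccccc1)c1ccccc1
Why: Appel bromination is selective for the primary allylic hydroxyl over the two hindered tertiary ones, and the neutral conditions avoid ionization of the dienyl carbinol at C6 before SN2 quaternization.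

**Step 14**
Reactants: 25 {(2E,4E)-5-[(1S,2R)-1,2-dihydroxy-2,6,6-trimethylcyclohexyl]-3-methylpenta-2,4-dien-1-yl}triphenylphosphonium bromide; 18 (2E,4E,6E,8E,10E)-2,7-dimethyl-11-[(2S,7aR)-4,4,7a-trimethyl-2,4,5,6,7,7a-hexahydro-1-benzofuran-2-yl]dodeca-2,4,6,8,10-pentaenal
Product: 26 (5R,6S,5'R,8'S)-5',8'-epoxy-5,6,5',8'-tetrahydro-β,β-carotene-5,6-diol
Conditions: 1,2-epoxybutane, EtOH, 70 °C, Ar, dark; chromatography on Et3N-deactivated silica, crystallization
Reagents that add atoms: none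
Why: Wittig olefination under neutral epoxide conditions tolerates the free diol and the acid-labile furanoid ether and forms C11=C12, which equilibrates thermally to the all-E polyene.

**Compound list**
1 | (R)-(−)-linalool, (3R)-3,7-dimethylocta-1,6-dien-3-ol | C=C[C@](C)(O)CCC=C(C)C | starting material
2 | (1R)-1,3,3-trimethyl-2-methylidenecyclohexan-1-ol | C=C1[C@](C)(O)CCCC1(C)C | intermediate
3 | (6R)-6,10,10-trimethyl-1,2,4-trioxaspiro[4.5]decan-6-ol (spiro ozonide, epimers at the spiro carbon) | C[C@@]1(O)CCCC(C)(C)C12OCOO2 | intermediate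
4 | (2R)-2-hydroxy-2,6,6-trimethylcyclohexan-1-one | O=C1[C@](C)(O)CCCC1(C)C | intermediate
5 | (2R)-2,6,6-trimethyl-2-[(triethylsilyl)oxy]cyclohexan-1-one | O=C1[C@](C)(O[Si](CC)(CC)CC)CCCC1(C)C | intermediate
6 | ethyl but-2-ynoate | CCOC(=O)C#CC | starting material
7 | ethyl (2Z)-3-(4,4,5,5-tetramethyl-1,3,2-dioxaborolan-2-yl)but-2-enoate | CCOC(=O)/C=C(\C)B1OC(C)(C)C(C)(C)O1 | intermediate
8 | ethynylmagnesium bromide | C#C[Mg]Br | starting material
9 | bromomagnesium (1R,2R)-1-ethynyl-2,6,6-trimethyl-2-[(triethylsilyl)oxy]cyclohexan-1-olate | C#C[C@]1(O[Mg]Br)C(C)(C)CCC[C@@]1(C)O[Si](CC)(CC)CC | intermediate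
10 | (1R,2R)-1-ethynyl-2,6,6-trimethyl-2-[(triethylsilyl)oxy]cyclohexyl methyl carbonate | C#C[C@]1(OC(=O)OC)C(C)(C)CCC[C@@]1(C)O[Si](CC)(CC)CC | intermediate
11 | ethyl (2E,4Ra)-3-methyl-5-{(2R)-2,6,6-trimethyl-2-[(triethylsilyl)oxy]cyclohexylidene}penta-2,4-dienoate | CCOC(=O)/C=C(C)/C=[C@@]=C1C(C)(C)CCC[C@@]1(C)O[Si](CC)(CC)CC | intermediate
12 | ethyl (2E,4Ra)-5-[(2R)-2-hydroxy-2,6,6-trimethylcyclohexylidene]-3-methylpenta-2,4-dienoate | CCOC(=O)/C=C(C)/C=[C@@]=C1C(C)(C)CCC[C@@]1(C)O | intermediate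
13 | ethyl (2E)-3-[(2S,7aR)-4,4,7a-trimethyl-2,4,5,6,7,7a-hexahydro-1-benzofuran-2-yl]but-2-enoate | CCOC(=O)/C=C(\C)[C@@H]1C=C2C(C)(C)CCC[C@@]2(C)O1 | intermediate
14 | (2E)-3-[(2S,7aR)-4,4,7a-trimethyl-2,4,5,6,7,7a-hexahydro-1-benzofuran-2-yl]but-2-en-1-ol | OC/C=C(\C)[C@@H]1C=C2C(C)(C)CCC[C@@]2(C)O1 | intermediate
15 | (2S,7aR)-2-[(2E)-4-bromobut-2-en-2-yl]-4,4,7a-trimethyl-2,4,5,6,7,7a-hexahydro-1-benzofuran | BrC/C=C(\C)[C@@H]1C=C2C(C)(C)CCC[C@@]2(C)O1 | intermediate
16 | {(2E)-3-[(2S,7aR)-4,4,7a-trimethyl-2,4,5,6,7,7a-hexahydro-1-benzofuran-2-yl]but-2-en-1-yl}triphenylphosphonium bromide | [Br-].C(/C=C(\C)[C@@H]1C=C2C(C)(C)CCC[C@@]2(C)O1)[P+](c3ccccc3)(c4ccccc4)c5ccccc5 | intermediate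
17 | (2E,4E,6E)-2,7-dimethylocta-2,4,6-trienedial | O=C/C(C)=C/C=C/C=C(C)/C=O | starting material
18 | (2E,4E,6E,8E,10E)-2,7-dimethyl-11-[(2S,7aR)-4,4,7a-trimethyl-2,4,5,6,7,7a-hexahydro-1-benzofuran-2-yl]dodeca-2,4,6,8,10-pentaenal | O=C/C(C)=C/C=C/C=C(C)/C=C/C=C(\C)[C@@H]1C=C2C(C)(C)CCC[C@@]2(C)O1 | intermediate
19 | (2E)-3-methylpent-2-en-4-yn-1-ol | C#C/C(C)=C/CO | starting material
20 | dilithium salt of 19 (lithium alkoxide and lithium acetylide) | [Li]C#C/C(C)=C/CO[Li] | intermediate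
21 | (2E)-5-{(1R,2R)-1-hydroxy-2,6,6-trimethyl-2-[(triethylsilyl)oxy]cyclohexyl}-3-methylpent-2-en-4-yn-1-ol | OC/C=C(C)/C#C[C@]1(O)C(C)(C)CCC[C@@]1(C)O[Si](CC)(CC)CC | intermediate
22 | (2E,4E)-5-{(1S,2R)-1-hydroxy-2,6,6-trimethyl-2-[(triethylsilyl)oxy]cyclohexyl}-3-methylpenta-2,4-dien-1-ol | OC/C=C(C)/C=C/[C@]1(O)C(C)(C)CCC[C@@]1(C)O[Si](CC)(CC)CC | intermediate
23 | (2E,4E)-5-[(1S,2R)-1,2-dihydroxy-2,6,6-trimethylcyclohexyl]-3-methylpenta-2,4-dien-1-ol | OC/C=C(C)/C=C/[C@]1(O)C(C)(C)CCC[C@@]1(C)O | intermediate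
24 | (1S,2R)-1-[(1E,3E)-5-bromo-3-methylpenta-1,3-dien-1-yl]-2,6,6-trimethylcyclohexane-1,2-diol | BrC/C=C(C)/C=C/[C@]1(O)C(C)(C)CCC[C@@]1(C)O | intermediate
25 | {(2E,4E)-5-[(1S,2R)-1,2-dihydroxy-2,6,6-trimethylcyclohexyl]-3-methylpenta-2,4-dien-1-yl}triphenylphosphonium bromide | [Br-].C(/C=C(C)/C=C/[C@]1(O)C(C)(C)CCC[C@@]1(C)O)[P+](c2ccccc2)(c3ccccc3)c4ccccc4 | intermediate
26 | (5R,6S,5'R,8'S)-5',8'-epoxy-5,6,5',8'-tetrahydro-β,β-carotene-5,6-diol | CC(/C=C/C=C(C)/C=C/[C@]1(O)C(C)(C)CCC[C@@]1(C)O)=C\C=C\C=C(C)\C=C\C=C(/C)[C@@H]1C=C2C(C)(C)CCC[C@@]2(C)O1 | target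

**Step count**
Total steps: 14. Longest linear sequence: 10 (steps 1, 2, 3, 5, 6, 7, 8, 9, 10, 14).

**Steps most likely to fail**

Step 1 (the proposed new cycloisomerization). Risks are hydrogen-atom transfer to the vinyl group followed by 5-exo closure to cyclopentanols, 7-endo closure, or simple alkene isomerization without ring closure. The fallback uses known chemistry, sets out from 1 and comes back at 4. Hydroxyl-directed epoxidation of the vinyl group with VO(acac)2 and t-BuOOH gives (2R)-6-methyl-2-(oxiran-2-yl)hept-5-en-2-ol F1. Cleavage of the oxirane with H5IO6 in aqueous THF gives (2R)-2-hydroxy-2,6-dimethylhept-5-enal F2. Iron-hydride MHAT reductive alkene–carbonyl cyclization (Fe(acac)3, PhSiH3, EtOH, 60 °C; tertiary radical adds 6-exo to the aldehyde) gives (1R)-1,3,3-trimethylcyclohexane-1,2-diol F3 as a mixture at the secondary carbinol. Swern oxidation of that secondary alcohol returns ketone 4.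

Step 6 (palladium allene coupling). Risks are slow transmetalation of the pinacol boronate and loss of axial purity through epimerization of the allenylpalladium species. The fallback sets out from 5 and 8 and comes back at 11, replacing palladium cross-coupling of a carbonate by copper-mediated γ-selective substitution of a phosphate. The alkoxide 9 is quenched with ClP(O)(OEt)2 instead of methyl chloroformate to give diethyl (1R,2R)-1-ethynyl-2,6,6-trimethyl-2-[(triethylsilyl)oxy]cyclohexyl phosphate F4. F4 is then treated with boronate 7, CuCl (10 mol%), the ligand 1,3-bis(2,6-diisopropylphenyl)imidazol-2-ylidene and LiOt-Bu in THF. The alkenylcopper (monovalent copper) attacks the alkyne terminus anti to the phosphate and gives the same (Ra) allene 11.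

Step 10 (Wittig reaction of the furanoid ylide). The ylide carries the ring oxygen at the δ-carbon, so vinylogous β-elimination that opens the dihydrofuran, or loss of C8' integrity, can compete. The fallback sets out from 14, 25 and 17 and comes back at 26 with the polarity of the C11'=C12' disconnection reversed. MnO2 oxidation of 14 gives (2E)-3-[(2S,7aR)-4,4,7a-trimethyl-2,4,5,6,7,7a-hexahydro-1-benzofuran-2-yl]but-2-enal F5. Wittig reaction of 25 with excess 17 (1,2-epoxybutane, EtOH) gives (2E,4E,6E,8E,10E,12E)-13-[(1S,2R)-1,2-dihydroxy-2,6,6-trimethylcyclohexyl]-2,7,11-trimethyltrideca-2,4,6,8,10,12-hexaenal F6. NaBH4 reduction gives (2E,4E,6E,8E,10E,12E)-13-[(1S,2R)-1,2-dihydroxy-2,6,6-trimethylcyclohexyl]-2,7,11-trimethyltrideca-2,4,6,8,10,12-hexaen-1-ol F7. CBr4/PPh3 gives (1S,2R)-1-[(1E,3E,5E,7E,9E,11E)-13-bromo-3,7,12-trimethyltrideca-1,3,5,7,9,11-hexaen-1-yl]-2,6,6-trimethylcyclohexane-1,2-diol F8, which is quaternized with PPh3 to [(2E,4E,6E,8E,10E,12E)-13-[(1S,2R)-1,2-dihydroxy-2,6,6-trimethylcyclohexyl]-2,7,11-trimethyltrideca-2,4,6,8,10,12-hexaen-1-yl]triphenylphosphonium bromide F9. Wittig reaction of F9 with F5 under the conditions of step 14 gives 26.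

**Further compounds**
F1 | step 1 | (2R)-6-methyl-2-(oxiran-2-yl)hept-5-en-2-ol | C1OC1[C@](C)(O)CCC=C(C)C
F2 | step 1 | (2R)-2-hydroxy-2,6-dimethylhept-5-enal | O=C[C@](C)(O)CCC=C(C)C
F3 | step 1 | (1R)-1,3,3-trimethylcyclohexane-1,2-diol | OC1[C@](C)(O)CCCC1(C)C
F4 | step 6 | diethyl (1R,2R)-1-ethynyl-2,6,6-trimethyl-2-[(triethylsilyl)oxy]cyclohexyl phosphate | C#C[C@]1(OP(=O)(OCC)OCC)C(C)(C)CCC[C@@]1(C)O[Si](CC)(CC)CC
F5 | step 10 | (2E)-3-[(2S,7aR)-4,4,7a-trimethyl-2,4,5,6,7,7a-hexahydro-1-benzofuran-2-yl]but-2-enal | O=C/C=C(\C)[C@@H]1C=C2C(C)(C)CCC[C@@]2(C)O1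
F6 | step 10 | (2E,4E,6E,8E,10E,12E)-13-[(1S,2R)-1,2-dihydroxy-2,6,6-trimethylcyclohexyl]-2,7,11-trimethyltrideca-2,4,6,8,10,12-hexaenal | CC(/C=C/C=C(C)/C=C/[C@]1(O)C(C)(C)CCC[C@@]1(C)O)=C\C=C\C=C(C)\C=O
F7 | step 10 | (2E,4E,6E,8E,10E,12E)-13-[(1S,2R)-1,2-dihydroxy-2,6,6-trimethylcyclohexyl]-2,7,11-trimethyltrideca-2,4,6,8,10,12-hexaen-1-ol | CC(/C=C/C=C(C)/C=C/[C@]1(O)C(C)(C)CCC[C@@]1(C)O)=C\C=C\C=C(C)\CO
F8 | step 10 | (1S,2R)-1-[(1E,3E,5E,7E,9E,11E)-13-bromo-3,7,12-trimethyltrideca-1,3,5,7,9,11-hexaen-1-yl]-2,6,6-trimethylcyclohexane-1,2-diol | CC(/C=C/C=C(C)/C=C/[C@]1(O)C(C)(C)CCC[C@@]1(C)O)=C\C=C\C=C(C)\CBr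
F9 | step 10 | [(2E,4E,6E,8E,10E,12E)-13-[(1S,2R)-1,2-dihydroxy-2,6,6-trimethylcyclohexyl]-2,7,11-trimethyltrideca-2,4,6,8,10,12-hexaen-1-yl]triphenylphosphonium bromide | [Br-].CC(/C=C/C=C(C)/C=C/[C@]1(O)C(C)(C)CCC[C@@]1(C)O)=C\C=C\C=C(C)\C[P+](c2ccccc2)(c3ccccc3)c4ccccc4
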